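## Retrosynthetic overview

Ring atoms are called C1 (bears the heptenyl group), C2 (CH2OH), C3 (CHOH next to C2), C4 (oxirane CH), C5 (quaternary oxirane carbon) and C6 (CHOH next to C5).
Enabling feature: C3 and C6 carry oxygen in a 1,4-relationship, C4 is the only ring carbon with hydrogen and is bonded to C3, and every ring atom can be raised to sp2; the epoxy-ene-diol is therefore the epoxidised, twice-reduced image of a p-benzoquinone with the substitution pattern that a chromium alkenylcarbene/alkyne/CO benzannulation writes.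
Late disconnections: side-chain acid from a C5 allyl group (cross-metathesis, then oxidation); C3 and C6 carbinols from an epoxyquinone by oxirane-directed hydride delivery; oxirane C4–C5 by enantioselective nucleophilic epoxidation of the quinone; C1–heptenyl by Suzuki coupling.
Key disconnection: the six-membered ring falls apart into an alkenyl(methoxy)carbene chromium complex (C6, C5, C4), a propargyl silyl ether (C1, C2) and one CO ligand (C3); the ring is closed last by the C3–C4 bond.
Ring order: carbocycle first (step 3), oxirane second (step 7).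

Key step: step 3

Assumption: the pseudoenantiomer of the cinchona phase-transfer catalyst can be chosen to deliver oxygen to the quinone face that gives the (1R,6S)-epoxide needed in step 7.

## Route

Step 1
Reactants: 1 2,3-dibromoprop-1-ene; 2 vinylmagnesium bromide CH2=CHMgBr
Product: 3 2-bromopenta-1,4-diene
Conditions: CuI (5 mol %), THF, −20 °C to rt
Reagents that add atoms: none
Why: Copper-catalysed Grignard cross-coupling at the allylic C–Br bond (SN2 and SN2' attack give the same product) leaves the vinylic bromide untouched.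

Step 2
Reactants: 3 2-bromopenta-1,4-diene; 4 hexacarbonylchromium Cr(CO)6
Product: 7 pentacarbonyl[methoxy(penta-1,4-dien-2-yl)methylidene]chromium, via penta-1,4-dien-2-yllithium 5 (not isolated), via lithium acylchromate 6 (not isolated)
Conditions: t-BuLi (2 equiv), Et2O, −78 °C; Cr(CO)6, Et2O, −78 °C to rt; Me3OBF4, CH2Cl2/H2O, 0 °C
Reagents that add atoms: trimethyloxonium tetrafluoroborate, C[O+](C)C.F[B-](F)(F)F
Why: Fischer carbene synthesis, in which bromine–lithium exchange, addition of the alkenyllithium to a CO ligand and O-methylation of the acylmetalate by the Meerwein salt follow one another.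

Step 3
Reactants: 7 pentacarbonyl[methoxy(penta-1,4-dien-2-yl)methylidene]chromium; 8 tert-butyldimethyl(prop-2-yn-1-yloxy)silane
Product: 11 2-{[(tert-butyldimethylsilyl)oxy]methyl}-4-methoxy-5-(prop-2-en-1-yl)phenyl acetate, via vinylketene chromium complex 9 (not isolated), via phenol 10 (not isolated)
Conditions: THF (0.05 M), 50 °C, Ar; then Ac2O, Et3N, DMAP (cat.), rt; then air, daylight, filtration through SiO2
Reagents that add atoms: acetic anhydride, CC(=O)OC(C)=O
Why: Thermal loss of one CO from the zerovalent chromium carbene lets the alkyne bind and insert with its unsubstituted terminus bonding to the carbene carbon (C6–C1), a CO ligand then inserts at the substituted alkyne carbon (C2–C3) to give the η4-vinylketene complex 9, and ring closure joins the ketene carbon C3 to the terminal CH2 carbon C4 of the former alkenyl group, tautomerisation giving phenol 10, which is trapped in the same flask as acetate 11. The closest known reaction type is the Dötz benzannulation of alkenyl(alkoxy)carbene chromium complexes with terminal alkynes, for which 2-substituted (isopropenyl-type) complexes are standard substrates. The single carbocycle is closed by a thermally allowed disrotatory 6π-electrocyclisation of the dienylketene held s-cis on the Cr(CO)3 template. No stereocentre is created, because the step delivers the ring at the aromatic oxidation level with C3–O, C6–O, the C2 carbon substituent and the C5 allyl group already in place, and the four stereocentres are set from it in steps 7 and 8. The selectivity needed is regiochemical: the CH2OSi group must end next to the CO-derived C3 and the alkyne hydrogen next to C6, which the large steric difference between the two termini of a terminal alkyne secures. The 2-substituted alkenyl group can cyclise only through its CH2 terminus, so C4 is the only carbon that can close the ring.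

Step 4
Reactants: 11 2-{[(tert-butyldimethylsilyl)oxy]methyl}-4-methoxy-5-(prop-2-en-1-yl)phenyl acetate
Product: 12 2-{[(tert-butyldimethylsilyl)oxy]methyl}-3-iodo-4-methoxy-5-(prop-2-en-1-yl)phenyl acetate
Conditions: N-iodosuccinimide (1.1 equiv), CF3CO2H (10 mol %), MeCN, 0 °C, dark
Reagents that add atoms: N-iodosuccinimide, O=C1CCC(=O)N1I
Why: Electrophilic aromatic iodination should occur ortho to the methoxy group, the strongest donor on the ring (its other ortho position and its para position are blocked and the acetoxy group activates only weakly), so iodine should enter at C1 between OMe and CH2OSi.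

Step 5
Reactants: 12 2-{[(tert-butyldimethylsilyl)oxy]methyl}-3-iodo-4-methoxy-5-(prop-2-en-1-yl)phenyl acetate; 13 (E)-hept-1-en-1-ylboronic acid
Product: 15 2-{[(tert-butyldimethylsilyl)oxy]methyl}-3-[(1E)-hept-1-en-1-yl]-4-methoxy-5-(prop-2-en-1-yl)phenol, via coupled aryl acetate 14 (not isolated)
Conditions: Pd(OAc)2 (5 mol %), SPhos (10 mol %), K3PO4, toluene/H2O (10:1), 70 °C, Ar; then MeOH, K2CO3 (cat.), rt
Reagents that add atoms: none
Why: Suzuki–Miyaura coupling with a dialkylbiarylphosphine ligand tolerates the doubly ortho-substituted aryl iodide and transfers the alkenyl group with retention of its E geometry, and the aryl acetate is then cleaved by methanolysis in the same flask.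

Step 6
Reactants: 15 2-{[(tert-butyldimethylsilyl)oxy]methyl}-3-[(1E)-hept-1-en-1-yl]-4-methoxy-5-(prop-2-en-1-yl)phenol
Product: 16 2-{[(tert-butyldimethylsilyl)oxy]methyl}-3-[(1E)-hept-1-en-1-yl]-5-(prop-2-en-1-yl)cyclohexa-2,5-diene-1,4-dione
Conditions: PhI(OAc)2 (1.1 equiv), MeCN/H2O (2:1), 0 °C
Reagents that add atoms: water, O
Why: Oxidative demethylation of a para-methoxyphenol by a hypervalent iodine reagent (water adds at the methoxy-bearing carbon and the hemiketal loses methanol) gives the para-quinone and spares the silyl ether and the three C=C bonds.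

Step 7
Reactants: 16 2-{[(tert-butyldimethylsilyl)oxy]methyl}-3-[(1E)-hept-1-en-1-yl]-5-(prop-2-en-1-yl)cyclohexa-2,5-diene-1,4-dione
Product: 17 (1R,6S)-4-{[(tert-butyldimethylsilyl)oxy]methyl}-3-[(1E)-hept-1-en-1-yl]-1-(prop-2-en-1-yl)-7-oxabicyclo[4.1.0]hept-3-ene-2,5-dione
Conditions: t-BuOOH (5.5 M in decane, 1.5 equiv), N-(9-anthracenylmethyl)cinchoninium or -cinchonidinium chloride (10 mol %; the pseudoenantiomer that gives the (1R,6S)-epoxide), K2CO3 (solid), toluene, −20 °C
Reagents that add atoms: tert-butyl hydroperoxide, CC(C)(C)OO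
Why: Asymmetric Weitz–Scheffer epoxidation under chiral phase-transfer catalysis, in which the peroxide anion should add to the unsubstituted C4 of the trisubstituted quinone double bond (the tetrasubstituted, dienyl-conjugated C1=C2 bond reacts much more slowly) while the chiral ammonium ion pair selects the enantiotopic face and so sets C4 and C5 together.

Step 8
Reactants: 17 (1R,6S)-4-{[(tert-butyldimethylsilyl)oxy]methyl}-3-[(1E)-hept-1-en-1-yl]-1-(prop-2-en-1-yl)-7-oxabicyclo[4.1.0]hept-3-ene-2,5-dione
Product: 18 (1S,2R,5S,6R)-4-{[(tert-butyldimethylsilyl)oxy]methyl}-3-[(1E)-hept-1-en-1-yl]-1-(prop-2-en-1-yl)-7-oxabicyclo[4.1.0]hept-3-ene-2,5-diol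
Conditions: i-Bu2AlH (1 M in toluene, 3.5 equiv), CH2Cl2, −78 °C; then aq. KNaC4H4O6
Reagents that add atoms: none
Why: 1,2-Reduction of both carbonyl groups by an aluminium hydride that binds the oxirane oxygen and delivers hydride on the oxirane face (at C6 this is also the face not blocked by the C5 allyl group) should place both new hydroxyl groups trans to the epoxide and cis to each other, setting C3 and C6.

Step 9
Reactants: 18 (1S,2R,5S,6R)-4-{[(tert-butyldimethylsilyl)oxy]methyl}-3-[(1E)-hept-1-en-1-yl]-1-(prop-2-en-1-yl)-7-oxabicyclo[4.1.0]hept-3-ene-2,5-diol; 19 methacrolein (2-methylprop-2-enal)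
Product: 20 (2E)-4-[(1S,2R,5S,6R)-4-{[(tert-butyldimethylsilyl)oxy]methyl}-3-[(1E)-hept-1-en-1-yl]-2,5-dihydroxy-7-oxabicyclo[4.1.0]hept-3-en-1-yl]-2-methylbut-2-enal
Conditions: second-generation Hoveyda–Grubbs catalyst (H2IMes)Cl2Ru=CH(C6H4-2-O-i-Pr) (2 × 5 mol %), methacrolein (10 equiv), CH2Cl2, 40 °C
Reagents that add atoms: none
Why: Olefin cross-metathesis of the monosubstituted allyl terminus with a 1,1-disubstituted enal should give the trisubstituted (E)-enal under thermodynamic control, while the hindered internal diene is not expected to engage the catalyst.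

Step 10
Reactants: 20 (2E)-4-[(1S,2R,5S,6R)-4-{[(tert-butyldimethylsilyl)oxy]methyl}-3-[(1E)-hept-1-en-1-yl]-2,5-dihydroxy-7-oxabicyclo[4.1.0]hept-3-en-1-yl]-2-methylbut-2-enal
Product: 21 (2E)-4-[(1S,2R,5S,6R)-4-{[(tert-butyldimethylsilyl)oxy]methyl}-3-[(1E)-hept-1-en-1-yl]-2,5-dihydroxy-7-oxabicyclo[4.1.0]hept-3-en-1-yl]-2-methylbut-2-enoic acid
Conditions: NaClO2 (3 equiv), NaH2PO4 (4 equiv), 2-methylbut-2-ene (20 equiv), t-BuOH/H2O (4:1), 0 °C to rt
Reagents that add atoms: sodium chlorite, [Na+].[O-]Cl=O
Why: Pinnick oxidation converts the enal into the acid without touching the alcohols, the epoxide or the alkenes, the hypochlorous acid formed being scavenged by the added alkene.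

Step 11
Reactants: 21 (2E)-4-[(1S,2R,5S,6R)-4-{[(tert-butyldimethylsilyl)oxy]methyl}-3-[(1E)-hept-1-en-1-yl]-2,5-dihydroxy-7-oxabicyclo[4.1.0]hept-3-en-1-yl]-2-methylbut-2-enoic acid
Product: 22 (2E)-4-[(1S,2R,5S,6R)-3-[(1E)-hept-1-en-1-yl]-2,5-dihydroxy-4-(hydroxymethyl)-7-oxabicyclo[4.1.0]hept-3-en-1-yl]-2-methylbut-2-enoic acid
Conditions: Et3N·3HF (5 equiv), MeCN, rt
Reagents that add atoms: none
Why: Fluoride-mediated cleavage of the primary silyl ether under near-neutral conditions avoids both acid opening of the epoxide and base-induced Payne migration.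

## Compound list

1 | 2,3-dibromoprop-1-ene | BrCC(Br)=C | starting material
2 | vinylmagnesium bromide CH2=CHMgBr | C=C[Mg]Br | starting material
3 | 2-bromopenta-1,4-diene | C=CCC(Br)=C | intermediate
4 | hexacarbonylchromium Cr(CO)6 | O=C=[Cr](=C=O)(=C=O)(=C=O)(=C=O)=C=O | starting material
5 | penta-1,4-dien-2-yllithium | [Li]C(=C)CC=C | intermediate
6 | lithium pentacarbonyl(2-methylidenepent-4-enoyl)chromate, Li[(CO)5Cr–C(O)C(=CH2)CH2CH=CH2] | [Li+].[O-]C(C(=C)CC=C)=[Cr](=C=O)(=C=O)(=C=O)(=C=O)=C=O | intermediate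
7 | pentacarbonyl[methoxy(penta-1,4-dien-2-yl)methylidene]chromium, (CO)5Cr=C(OMe)C(=CH2)CH2CH=CH2 | COC(C(=C)CC=C)=[Cr](=C=O)(=C=O)(=C=O)(=C=O)=C=O | intermediate
8 | tert-butyldimethyl(prop-2-yn-1-yloxy)silane | C#CCO[Si](C)(C)C(C)(C)C | starting material
9 | η4-vinylketene complex (OC)3Cr[CH2=C(CH2CH=CH2)–C(OMe)=CH–C(CH2OSiMe2-t-Bu)=C=O], alkenyl and ketene groups cis on the central C=C | C=CCC(=C)/C(OC)=C\C(CO[Si](C)(C)C(C)(C)C)=C=O.O=C=[Cr](=C=O)=C=O | intermediate
10 | 2-{[(tert-butyldimethylsilyl)oxy]methyl}-4-methoxy-5-(prop-2-en-1-yl)phenol (formed largely as its Cr(CO)3 π-complex) | COc1cc(CO[Si](C)(C)C(C)(C)C)c(O)cc1CC=C | intermediate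
11 | 2-{[(tert-butyldimethylsilyl)oxy]methyl}-4-methoxy-5-(prop-2-en-1-yl)phenyl acetate | COc1cc(CO[Si](C)(C)C(C)(C)C)c(OC(C)=O)cc1CC=C | intermediate
12 | 2-{[(tert-butyldimethylsilyl)oxy]methyl}-3-iodo-4-methoxy-5-(prop-2-en-1-yl)phenyl acetate | COc1c(I)c(CO[Si](C)(C)C(C)(C)C)c(OC(C)=O)cc1CC=C | intermediate
13 | (E)-hept-1-en-1-ylboronic acid | CCCCC/C=C/B(O)O | starting material
14 | 2-{[(tert-butyldimethylsilyl)oxy]methyl}-3-[(1E)-hept-1-en-1-yl]-4-methoxy-5-(prop-2-en-1-yl)phenyl acetate | CCCCC/C=C/c1c(OC)c(CC=C)cc(OC(C)=O)c1CO[Si](C)(C)C(C)(C)C | intermediate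
15 | 2-{[(tert-butyldimethylsilyl)oxy]methyl}-3-[(1E)-hept-1-en-1-yl]-4-methoxy-5-(prop-2-en-1-yl)phenol | CCCCC/C=C/c1c(OC)c(CC=C)cc(O)c1CO[Si](C)(C)C(C)(C)C | intermediate
16 | 2-{[(tert-butyldimethylsilyl)oxy]methyl}-3-[(1E)-hept-1-en-1-yl]-5-(prop-2-en-1-yl)cyclohexa-2,5-diene-1,4-dione | CCCCC/C=C/C1=C(CO[Si](C)(C)C(C)(C)C)C(=O)C=C(CC=C)C1=O | intermediate
17 | (1R,6S)-4-{[(tert-butyldimethylsilyl)oxy]methyl}-3-[(1E)-hept-1-en-1-yl]-1-(prop-2-en-1-yl)-7-oxabicyclo[4.1.0]hept-3-ene-2,5-dione | CCCCC/C=C/C1=C(CO[Si](C)(C)C(C)(C)C)C(=O)[C@H]2O[C@@]2(CC=C)C1=O | intermediate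
18 | (1S,2R,5S,6R)-4-{[(tert-butyldimethylsilyl)oxy]methyl}-3-[(1E)-hept-1-en-1-yl]-1-(prop-2-en-1-yl)-7-oxabicyclo[4.1.0]hept-3-ene-2,5-diol (both OH trans to the oxirane oxygen) | CCCCC/C=C/C1=C(CO[Si](C)(C)C(C)(C)C)[C@H](O)[C@H]2O[C@@]2(CC=C)[C@@H]1O | intermediate
19 | methacrolein (2-methylprop-2-enal) | CC(=C)C=O | starting material
20 | (2E)-4-[(1S,2R,5S,6R)-4-{[(tert-butyldimethylsilyl)oxy]methyl}-3-[(1E)-hept-1-en-1-yl]-2,5-dihydroxy-7-oxabicyclo[4.1.0]hept-3-en-1-yl]-2-methylbut-2-enal | CCCCC/C=C/C1=C(CO[Si](C)(C)C(C)(C)C)[C@H](O)[C@H]2O[C@@]2(C/C=C(\C)C=O)[C@@H]1O | intermediate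
21 | (2E)-4-[(1S,2R,5S,6R)-4-{[(tert-butyldimethylsilyl)oxy]methyl}-3-[(1E)-hept-1-en-1-yl]-2,5-dihydroxy-7-oxabicyclo[4.1.0]hept-3-en-1-yl]-2-methylbut-2-enoic acid | CCCCC/C=C/C1=C(CO[Si](C)(C)C(C)(C)C)[C@H](O)[C@H]2O[C@@]2(C/C=C(\C)C(=O)O)[C@@H]1O | intermediate
22 | (2E)-4-[(1S,2R,5S,6R)-3-[(1E)-hept-1-en-1-yl]-2,5-dihydroxy-4-(hydroxymethyl)-7-oxabicyclo[4.1.0]hept-3-en-1-yl]-2-methylbut-2-enoic acid | CCCCC/C=C/C1=C(CO)[C@H](O)[C@H]2O[C@@]2(C/C=C(\C)C(=O)O)[C@@H]1O | target

## Step count and risks

Total step count: 11.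
Longest linear sequence: 11 steps (from 1 to 22).

Steps most likely to fail:

Step 7. The ion-paired peroxide may discriminate the two quinone faces poorly, and the allyl-substituted quinone may isomerise under base before oxygen transfer. The fallback sets out from 16 and comes back at 18. Non-asymmetric Weitz–Scheffer epoxidation (30 % H2O2, Na2CO3, THF/H2O, 0 °C) should give 17 together with its mirror image, the (1S,6R)-epoxide F1. Reduction of the mixture as in step 8 should give 18 together with its enantiomer, the (1R,2S,5R,6S)-diol F2. Enzymatic kinetic resolution (Burkholderia cepacia lipase, vinyl acetate, t-BuOMe, 30 °C) should acylate the less hindered carbinol next to the oxirane CH only in the enantiomer that fits the empirical rule for lipase acylation of secondary alcohols. That enantiomer is 18, which gives the monoacetate F3, while F2 stays unacylated and is separated by chromatography. Methanolysis of F3 (K2CO3 cat., MeOH, 0 °C) returns 18.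

Step 8. Hydride may arrive on the face opposite to the oxirane at the less hindered carbonyl, so that facial selectivity at C3 is poor; reductive opening of the epoxide by the aluminium hydride is a second hazard. The fallback sets out from 17 and comes back at 18. A non-directed Luche reduction (NaBH4, CeCl3·7H2O, MeOH, −78 °C) is expected to reduce the carbonyl next to the oxirane CH anti to the oxirane and the hindered carbonyl anti to the allyl group. This would give the diol epimeric at the carbinol next to the oxirane CH, the (1S,2R,5R,6R)-diol F4. Mitsunobu inversion of this less hindered carbinol (4-nitrobenzoic acid, PPh3, DIAD, toluene, 0 °C) should give the 4-nitrobenzoate F5 with the required configuration. Methanolysis (K2CO3 cat., MeOH, 0 °C) returns 18.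

Step 4. Iodination may be slow at the flanked position, may occur at the other free ring position, or may be overtaken by iodo-functionalisation of the allyl double bond. The fallback sets out from 7 and 8 and comes back at 15. Sonogashira coupling of 8 with (E)-1-iodohept-1-ene (Pd(PPh3)2Cl2, CuI, Et3N, rt) gives tert-butyldimethyl{[(4E)-non-4-en-2-yn-1-yl]oxy}silane F6. Benzannulation of 7 with F6 (THF, 50 °C, then air) would place the heptenyl group in the ring during the key step and give phenol 15 directly, so that steps 4 and 5 fall away. This holds only if the silyloxymethyl terminus acts as the larger alkyne substituent, which is why it is not the main route.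

Further compounds
F1 | step 7 | (1S,6R)-4-{[(tert-butyldimethylsilyl)oxy]methyl}-3-[(1E)-hept-1-en-1-yl]-1-(prop-2-en-1-yl)-7-oxabicyclo[4.1.0]hept-3-ene-2,5-dione (enantiomer of 17) | CCCCC/C=C/C1=C(CO[Si](C)(C)C(C)(C)C)C(=O)[C@@H]2O[C@]2(CC=C)C1=O
F2 | step 7 | (1R,2S,5R,6S)-4-{[(tert-butyldimethylsilyl)oxy]methyl}-3-[(1E)-hept-1-en-1-yl]-1-(prop-2-en-1-yl)-7-oxabicyclo[4.1.0]hept-3-ene-2,5-diol (enantiomer of 18) | CCCCC/C=C/C1=C(CO[Si](C)(C)C(C)(C)C)[C@@H](O)[C@@H]2O[C@]2(CC=C)[C@H]1O
F3 | step 7 | monoacetate of 18 at the carbinol next to the oxirane CH, (1S,2R,5S,6R) in the numbering of 18 | CCCCC/C=C/C1=C(CO[Si](C)(C)C(C)(C)C)[C@H](OC(C)=O)[C@H]2O[C@@]2(CC=C)[C@@H]1O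
F4 | step 8 | (1S,2R,5R,6R)-4-{[(tert-butyldimethylsilyl)oxy]methyl}-3-[(1E)-hept-1-en-1-yl]-1-(prop-2-en-1-yl)-7-oxabicyclo[4.1.0]hept-3-ene-2,5-diol (epimer of 18 at the carbinol next to the oxirane CH) | CCCCC/C=C/C1=C(CO[Si](C)(C)C(C)(C)C)[C@@H](O)[C@H]2O[C@@]2(CC=C)[C@@H]1O
F5 | step 8 | 4-nitrobenzoate of 18 at the carbinol next to the oxirane CH, (1S,2R,5S,6R) in the numbering of 18 | CCCCC/C=C/C1=C(CO[Si](C)(C)C(C)(C)C)[C@H](OC(=O)c3ccc(cc3)[N+](=O)[O-])[C@H]2O[C@@]2(CC=C)[C@@H]1O
F6 | step 4 | tert-butyldimethyl{[(4E)-non-4-en-2-yn-1-yl]oxy}silane | CCCCC/C=C/C#CCO[Si](C)(C)C(C)(C)C
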